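**Retrosynthetic overview**
1. Target 31 ⇐ bis-silyl ether 30 ⇐ 4-hydroxy-2-pyranone 29 (desilylation, O-methylation); the only ring, the 2-pyranone, is closed last by lactonisation of 3,5-diketo ester 28.
2. 28 ⇐ C5–C6 bond (pyranone numbering) by an intermolecular aldol of the dianion of ethyl 2-methylacetoacetate 25 with α-silyloxy aldehyde 24, then oxidation.
3. 24 ⇐ imide 19 by auxiliary-controlled α-hydroxylation (C1'); 19 ⇐ ester 16 by Johnson–Claisen rearrangement of allylic alcohol 13 (sets C2' and the (E)-C3'=C4' alkene by 1,3-chirality transfer).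
4. 13 ⇐ aldehyde 8 by Wittig enone formation ((E)-C6'=C7') and CBS reduction (C8'); 8 ⇐ Evans syn-aldol of 1 with tiglic aldehyde 2 (sets C5' and the relay carbinol C4').
5. Ring order: one ring only, formed in step 18.

Assumption: C1'–C9' are the side-chain carbons counted from the pyranone; TBS = tert-butyldimethylsilyl, TES = triethylsilyl; 1, 2, 9, 14 and 25 are bought.

**Route**

Step 1
Reactants: 1 (R)-4-benzyl-3-propanoyl-1,3-oxazolidin-2-one; 2 (E)-2-methylbut-2-enal (tiglic aldehyde)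
Product: 5 (R)-4-benzyl-3-[(2R,3R,4E)-3-hydroxy-2,4-dimethylhex-4-enoyl]-1,3-oxazolidin-2-one, via Z-dibutylboron enolate 3 (not isolated), via boron aldolate 4 (not isolated)
Conditions: Bu2BOTf, i-Pr2NEt, CH2Cl2, 0 °C; 2, −78 → 0 °C; then aq. NaH2PO4/Na2HPO4 (pH 7), MeOH, 30% H2O2, 0 °C
Reagents that add atoms: none
Why: Evans syn-aldol reaction, in which the Z-boron enolate reacts through a Zimmerman–Traxler chair on the face away from the benzyl group, giving the 2,3-syn adduct that fixes C5' and the relay carbinol C4' (both R in 5).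

Step 2
Reactants: 5 (R)-4-benzyl-3-[(2R,3R,4E)-3-hydroxy-2,4-dimethylhex-4-enoyl]-1,3-oxazolidin-2-one
Product: 6 (2R,3R,4E)-3-hydroxy-N-methoxy-N,2,4-trimethylhex-4-enamide
Conditions: MeNH(OMe)·HCl, AlMe3, CH2Cl2, −20 → 0 °C; then 0.5 M HCl
Reagents that add atoms: N,O-dimethylhydroxylamine hydrochloride, CNOC.Cl
Why: Weinreb transamidation of the aldol imide, assisted by the free β-hydroxyl, displaces the auxiliary without touching either stereocentre.

Step 3
Reactants: 6 (2R,3R,4E)-3-hydroxy-N-methoxy-N,2,4-trimethylhex-4-enamide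
Product: 7 (2R,3R,4E)-N-methoxy-N,2,4-trimethyl-3-(triethylsilyloxy)hex-4-enamide
Conditions: Et3SiOTf, 2,6-lutidine, CH2Cl2, −78 °C
Reagents that add atoms: triethylsilyl triflate, CC[Si](CC)(CC)OS(=O)(=O)C(F)(F)F
Why: Silyl ether formation with a silyl triflate is fast even on this hindered allylic alcohol and gives a group that can later be removed in the presence of a TBS ether.

Step 4
Reactants: 7 (2R,3R,4E)-N-methoxy-N,2,4-trimethyl-3-(triethylsilyloxy)hex-4-enamide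
Product: 8 (2R,3R,4E)-2,4-dimethyl-3-(triethylsilyloxy)hex-4-enal
Conditions: i-Bu2AlH, THF, −78 °C; then aq. potassium sodium tartrate
Reagents that add atoms: none
Why: Partial reduction of a Weinreb amide stops cleanly at the aldehyde, and the cold neutral work-up keeps the α-stereocentre intact.

Step 5
Reactants: 8 (2R,3R,4E)-2,4-dimethyl-3-(triethylsilyloxy)hex-4-enal; 9 3-(triphenylphosphoranylidene)butan-2-one
Product: 10 (3E,5S,6R,7E)-3,5,7-trimethyl-6-(triethylsilyloxy)nona-3,7-dien-2-one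
Conditions: 9 (2 equiv), toluene, 90 °C
Reagents that add atoms: none
Why: Wittig olefination with an α-branched acyl-stabilised ylide is strongly E-selective and builds the C6'=C7' trisubstituted alkene with C8' and C9' attached.

Step 6
Reactants: 10 (3E,5S,6R,7E)-3,5,7-trimethyl-6-(triethylsilyloxy)nona-3,7-dien-2-one
Product: 11 (2R,3E,5S,6R,7E)-3,5,7-trimethyl-6-(triethylsilyloxy)nona-3,7-dien-2-ol
Conditions: (S)-2-methyl-CBS-oxazaborolidine (20 mol%), catecholborane, toluene, −78 °C; then MeOH, H2O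
Reagents that add atoms: none
Why: Corey–Bakshi–Shibata reduction, in which the alkenyl group acts as the large substituent so the (S)-catalyst delivers hydride to give the (R)-allylic alcohol at C8', with catecholborane sparing the alkenes.

Step 7
Reactants: 11 (2R,3E,5S,6R,7E)-3,5,7-trimethyl-6-(triethylsilyloxy)nona-3,7-dien-2-ol
Product: 12 (2R,3E,5S,6R,7E)-2-(tert-butyldimethylsilyloxy)-3,5,7-trimethyl-6-(triethylsilyloxy)nona-3,7-diene
Conditions: t-BuMe2SiCl, imidazole, DMF, rt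
Reagents that add atoms: tert-butyldimethylsilyl chloride, CC(C)(C)[Si](C)(C)Cl
Why: Standard silylation protects the C8' alcohol with a group about a hundred times more acid-stable than the TES ether.

Step 8
Reactants: 12 (2R,3E,5S,6R,7E)-2-(tert-butyldimethylsilyloxy)-3,5,7-trimethyl-6-(triethylsilyloxy)nona-3,7-diene
Product: 13 (2E,4R,5S,6E,8R)-8-(tert-butyldimethylsilyloxy)-3,5,7-trimethylnona-2,6-dien-4-ol
Conditions: PPTS (0.1 equiv), MeOH/CH2Cl2, 0 °C
Reagents that add atoms: none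
Why: Selective acid-catalysed methanolysis removes the more labile TES ether and frees the C4' allylic alcohol while the TBS ether stays.

Step 9
Reactants: 13 (2E,4R,5S,6E,8R)-8-(tert-butyldimethylsilyloxy)-3,5,7-trimethylnona-2,6-dien-4-ol; 14 triethyl orthoacetate
Product: 16 ethyl (3R,4E,6R,7E,9R)-9-(tert-butyldimethylsilyloxy)-3,4,6,8-tetramethyldeca-4,7-dienoate, via ketene acetal 15 (not isolated)
Conditions: 14 (excess), EtCO2H (cat.), 135 °C, EtOH distilled off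
Reagents that add atoms: none
Why: Johnson–Claisen rearrangement through a chair transition state with the C5'-bearing substituent equatorial gives the (E)-C3'=C4' alkene and transfers the C4' (R) configuration suprafacially to the new C2' centre.

Step 10
Reactants: 16 ethyl (3R,4E,6R,7E,9R)-9-(tert-butyldimethylsilyloxy)-3,4,6,8-tetramethyldeca-4,7-dienoate
Product: 17 (3R,4E,6R,7E,9R)-9-(tert-butyldimethylsilyloxy)-3,4,6,8-tetramethyldeca-4,7-dienoic acid
Conditions: LiOH, THF/MeOH/H2O, rt; then 1 M HCl to pH 4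
Reagents that add atoms: lithium hydroxide, [Li+].[OH-]
Why: Saponification is safe because the only stereocentre near the carboxyl is β and cannot epimerise, and the secondary TBS ether tolerates LiOH.

Step 11
Reactants: 17 (3R,4E,6R,7E,9R)-9-(tert-butyldimethylsilyloxy)-3,4,6,8-tetramethyldeca-4,7-dienoic acid
Product: 19 (S)-4-benzyl-3-[(3R,4E,6R,7E,9R)-9-(tert-butyldimethylsilyloxy)-3,4,6,8-tetramethyldeca-4,7-dienoyl]-1,3-oxazolidin-2-one, via mixed pivalic anhydride 18 (not isolated)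
Conditions: t-BuCOCl, Et3N, THF, −20 °C; then LiCl, (S)-4-benzyl-1,3-oxazolidin-2-one, −20 °C → rt
Reagents that add atoms: (S)-4-benzyl-1,3-oxazolidin-2-one, O=C1OC[C@H](Cc2ccccc2)N1
Why: N-acylation through the mixed anhydride occurs at the less hindered carbonyl and installs the auxiliary that will control C1'.

Step 12
Reactants: 19 (S)-4-benzyl-3-[(3R,4E,6R,7E,9R)-9-(tert-butyldimethylsilyloxy)-3,4,6,8-tetramethyldeca-4,7-dienoyl]-1,3-oxazolidin-2-one
Product: 21 (S)-4-benzyl-3-[(2S,3S,4E,6R,7E,9R)-9-(tert-butyldimethylsilyloxy)-2-hydroxy-3,4,6,8-tetramethyldeca-4,7-dienoyl]-1,3-oxazolidin-2-one, via sodium enolate 20 (not isolated)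
Conditions: NaN(SiMe3)2, THF, −78 °C; 2-(phenylsulfonyl)-3-phenyloxaziridine, −78 °C; then AcOH
Reagents that add atoms: 2-(phenylsulfonyl)-3-phenyloxaziridine, O=S(=O)(c1ccccc1)N1OC1c1ccccc1
Why: Evans–Davis enolate hydroxylation, in which the chelated Z-sodium enolate is oxidised on the face opposite the benzyl group, sets C1' as S and so gives the 1',2'-anti relationship.

Step 13
Reactants: 21 (S)-4-benzyl-3-[(2S,3S,4E,6R,7E,9R)-9-(tert-butyldimethylsilyloxy)-2-hydroxy-3,4,6,8-tetramethyldeca-4,7-dienoyl]-1,3-oxazolidin-2-one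
Product: 22 (S)-4-benzyl-3-[(2S,3S,4E,6R,7E,9R)-2,9-bis(tert-butyldimethylsilyloxy)-3,4,6,8-tetramethyldeca-4,7-dienoyl]-1,3-oxazolidin-2-one
Conditions: t-BuMe2SiOTf, 2,6-lutidine, CH2Cl2, −78 → 0 °C
Reagents that add atoms: tert-butyldimethylsilyl triflate, CC(C)(C)[Si](C)(C)OS(=O)(=O)C(F)(F)F
Why: Silyl triflate protection of the hindered α-hydroxyl blocks retro-aldol and epimerisation pathways in the later basic steps.

Step 14
Reactants: 22 (S)-4-benzyl-3-[(2S,3S,4E,6R,7E,9R)-2,9-bis(tert-butyldimethylsilyloxy)-3,4,6,8-tetramethyldeca-4,7-dienoyl]-1,3-oxazolidin-2-one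
Product: 23 (2S,3S,4E,6R,7E,9R)-2,9-bis(tert-butyldimethylsilyloxy)-3,4,6,8-tetramethyldeca-4,7-dien-1-ol
Conditions: LiBH4, THF, 0 °C → rt; then H2O
Reagents that add atoms: none
Why: Reductive cleavage of the N-acyl oxazolidinone with LiBH4 gives the primary alcohol and returns the auxiliary without affecting C1'.

Step 15
Reactants: 23 (2S,3S,4E,6R,7E,9R)-2,9-bis(tert-butyldimethylsilyloxy)-3,4,6,8-tetramethyldeca-4,7-dien-1-ol
Product: 24 (2S,3S,4E,6R,7E,9R)-2,9-bis(tert-butyldimethylsilyloxy)-3,4,6,8-tetramethyldeca-4,7-dienal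
Conditions: Dess–Martin periodinane, CH2Cl2, 0 °C → rt
Reagents that add atoms: none
Why: Dess–Martin oxidation is mild and non-basic, so the α-silyloxy aldehyde forms without epimerisation and is used at once.

Step 16
Reactants: 24 (2S,3S,4E,6R,7E,9R)-2,9-bis(tert-butyldimethylsilyloxy)-3,4,6,8-tetramethyldeca-4,7-dienal; 25 ethyl 2-methyl-3-oxobutanoate
Product: 27 ethyl (6S,7S,8E,10R,11E,13R)-6,13-bis(tert-butyldimethylsilyloxy)-5-hydroxy-2,7,8,10,12-pentamethyl-3-oxotetradeca-8,11-dienoate (C2/C5 epimer mixture), via sodium lithium dianion 26 (not isolated)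
Conditions: 25, NaH, THF, 0 °C; n-BuLi, 0 °C; then 24, −78 °C; then AcOH
Reagents that add atoms: none
Why: Intermolecular aldol addition of the Weiler dianion through its terminal carbon joins the side-chain aldehyde to the pyranone carbons, and the two uncontrolled centres (C2, C5) are erased in steps 17 and 18.

Step 17
Reactants: 27 ethyl (6S,7S,8E,10R,11E,13R)-6,13-bis(tert-butyldimethylsilyloxy)-5-hydroxy-2,7,8,10,12-pentamethyl-3-oxotetradeca-8,11-dienoate
Product: 28 ethyl (6S,7S,8E,10R,11E,13R)-6,13-bis(tert-butyldimethylsilyloxy)-2,7,8,10,12-pentamethyl-3,5-dioxotetradeca-8,11-dienoate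
Conditions: Dess–Martin periodinane, CH2Cl2, rt
Reagents that add atoms: none
Why: Dess–Martin oxidation of a β-hydroxy ketone gives the enolised 1,3-diketone without retro-aldol cleavage.

Step 18
Reactants: 28 ethyl (6S,7S,8E,10R,11E,13R)-6,13-bis(tert-butyldimethylsilyloxy)-2,7,8,10,12-pentamethyl-3,5-dioxotetradeca-8,11-dienoate
Product: 29 6-[(1S,2S,3E,5R,6E,8R)-1,8-bis(tert-butyldimethylsilyloxy)-2,3,5,7-tetramethylnona-3,6-dien-1-yl]-4-hydroxy-3-methyl-2H-pyran-2-one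
Conditions: DBU, toluene, rt → 40 °C
Reagents that add atoms: none
Why: Base-mediated lactonisation, in which the enol oxygen of the C5 ketone attacks the ester, closes the 4-hydroxy-2-pyranone; the diketone is deprotonated between its carbonyls, which shields the C1' hydrogen.

Step 19
Reactants: 29 6-[(1S,2S,3E,5R,6E,8R)-1,8-bis(tert-butyldimethylsilyloxy)-2,3,5,7-tetramethylnona-3,6-dien-1-yl]-4-hydroxy-3-methyl-2H-pyran-2-one
Product: 30 6-[(1S,2S,3E,5R,6E,8R)-1,8-bis(tert-butyldimethylsilyloxy)-2,3,5,7-tetramethylnona-3,6-dien-1-yl]-4-methoxy-3-methyl-2H-pyran-2-one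
Conditions: Me2SO4, K2CO3, acetone, rt → 50 °C
Reagents that add atoms: dimethyl sulfate, COS(=O)(=O)OC
Why: O-methylation of the pyranone anion with dimethyl sulfate and carbonate favours the 4-oxygen, giving the 4-methoxy-2-pyranone and not the 2-methoxy-4-pyranone.

Step 20
Reactants: 30 6-[(1S,2S,3E,5R,6E,8R)-1,8-bis(tert-butyldimethylsilyloxy)-2,3,5,7-tetramethylnona-3,6-dien-1-yl]-4-methoxy-3-methyl-2H-pyran-2-one
Product: 31 6-[(1S,2S,3E,5R,6E,8R)-1,8-dihydroxy-2,3,5,7-tetramethylnona-3,6-dien-1-yl]-4-methoxy-3-methyl-2H-pyran-2-one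
Conditions: HF·pyridine, pyridine, THF, 0 °C → rt
Reagents that add atoms: none
Why: Buffered fluoride desilylation removes both TBS ethers without ionising the allylic C8' alcohol or opening the pyranone.

**Compound list**

1 | (R)-4-benzyl-3-propanoyl-1,3-oxazolidin-2-one | CCC(=O)N1[C@H](Cc2ccccc2)COC1=O | starting material
2 | (E)-2-methylbut-2-enal (tiglic aldehyde) | C/C=C(\C)C=O | starting material
3 | Z-dibutylboron enolate of 1 | C/C=C(\OB(CCCC)CCCC)N1[C@H](Cc2ccccc2)COC1=O | intermediate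
4 | O-dibutylboryl aldolate of 5 | C/C=C(\C)[C@H](OB(CCCC)CCCC)[C@@H](C)C(=O)N1[C@H](Cc2ccccc2)COC1=O | intermediate
5 | (R)-4-benzyl-3-[(2R,3R,4E)-3-hydroxy-2,4-dimethylhex-4-enoyl]-1,3-oxazolidin-2-one | C/C=C(\C)[C@H](O)[C@@H](C)C(=O)N1[C@H](Cc2ccccc2)COC1=O | intermediate
6 | (2R,3R,4E)-3-hydroxy-N-methoxy-N,2,4-trimethylhex-4-enamide | C/C=C(\C)[C@H](O)[C@@H](C)C(=O)N(C)OC | intermediate
7 | (2R,3R,4E)-N-methoxy-N,2,4-trimethyl-3-(triethylsilyloxy)hex-4-enamide | C/C=C(\C)[C@H](O[Si](CC)(CC)CC)[C@@H](C)C(=O)N(C)OC | intermediate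
8 | (2R,3R,4E)-2,4-dimethyl-3-(triethylsilyloxy)hex-4-enal | C/C=C(\C)[C@H](O[Si](CC)(CC)CC)[C@@H](C)C=O | intermediate
9 | 3-(triphenylphosphoranylidene)butan-2-one | CC(=O)C(C)=P(c1ccccc1)(c1ccccc1)c1ccccc1 | starting material
10 | (3E,5S,6R,7E)-3,5,7-trimethyl-6-(triethylsilyloxy)nona-3,7-dien-2-one | C/C=C(\C)[C@H](O[Si](CC)(CC)CC)[C@@H](C)/C=C(\C)C(C)=O | intermediate
11 | (2R,3E,5S,6R,7E)-3,5,7-trimethyl-6-(triethylsilyloxy)nona-3,7-dien-2-ol | C/C=C(\C)[C@H](O[Si](CC)(CC)CC)[C@@H](C)/C=C(\C)[C@@H](C)O | intermediate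
12 | (2R,3E,5S,6R,7E)-2-(tert-butyldimethylsilyloxy)-3,5,7-trimethyl-6-(triethylsilyloxy)nona-3,7-diene | C/C=C(\C)[C@H](O[Si](CC)(CC)CC)[C@@H](C)/C=C(\C)[C@@H](C)O[Si](C)(C)C(C)(C)C | intermediate
13 | (2E,4R,5S,6E,8R)-8-(tert-butyldimethylsilyloxy)-3,5,7-trimethylnona-2,6-dien-4-ol | C/C=C(\C)[C@H](O)[C@@H](C)/C=C(\C)[C@@H](C)O[Si](C)(C)C(C)(C)C | intermediate
14 | triethyl orthoacetate (1,1,1-triethoxyethane) | CC(OCC)(OCC)OCC | starting material
15 | ketene ethyl acetal of 13 (1-ethoxyvinyl ether of the C4' alcohol) | C=C(OCC)O[C@@H](/C(C)=C/C)[C@@H](C)/C=C(\C)[C@@H](C)O[Si](C)(C)C(C)(C)C | intermediate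
16 | ethyl (3R,4E,6R,7E,9R)-9-(tert-butyldimethylsilyloxy)-3,4,6,8-tetramethyldeca-4,7-dienoate | CCOC(=O)C[C@@H](C)/C(C)=C/[C@@H](C)/C=C(\C)[C@@H](C)O[Si](C)(C)C(C)(C)C | intermediate
17 | (3R,4E,6R,7E,9R)-9-(tert-butyldimethylsilyloxy)-3,4,6,8-tetramethyldeca-4,7-dienoic acid | OC(=O)C[C@@H](C)/C(C)=C/[C@@H](C)/C=C(\C)[C@@H](C)O[Si](C)(C)C(C)(C)C | intermediate
18 | mixed anhydride of 17 with 2,2-dimethylpropanoic acid | CC(C)(C)C(=O)OC(=O)C[C@@H](C)/C(C)=C/[C@@H](C)/C=C(\C)[C@@H](C)O[Si](C)(C)C(C)(C)C | intermediate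
19 | (S)-4-benzyl-3-[(3R,4E,6R,7E,9R)-9-(tert-butyldimethylsilyloxy)-3,4,6,8-tetramethyldeca-4,7-dienoyl]-1,3-oxazolidin-2-one | O=C(C[C@@H](C)/C(C)=C/[C@@H](C)/C=C(\C)[C@@H](C)O[Si](C)(C)C(C)(C)C)N1[C@@H](Cc2ccccc2)COC1=O | intermediate
20 | Z-sodium enolate of 19 | [Na+].[O-]/C(=C\[C@@H](C)/C(C)=C/[C@@H](C)/C=C(\C)[C@@H](C)O[Si](C)(C)C(C)(C)C)N1[C@@H](Cc2ccccc2)COC1=O | intermediate
21 | (S)-4-benzyl-3-[(2S,3S,4E,6R,7E,9R)-9-(tert-butyldimethylsilyloxy)-2-hydroxy-3,4,6,8-tetramethyldeca-4,7-dienoyl]-1,3-oxazolidin-2-one | O=C([C@@H](O)[C@@H](C)/C(C)=C/[C@@H](C)/C=C(\C)[C@@H](C)O[Si](C)(C)C(C)(C)C)N1[C@@H](Cc2ccccc2)COC1=O | intermediate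
22 | (S)-4-benzyl-3-[(2S,3S,4E,6R,7E,9R)-2,9-bis(tert-butyldimethylsilyloxy)-3,4,6,8-tetramethyldeca-4,7-dienoyl]-1,3-oxazolidin-2-one | O=C([C@@H](O[Si](C)(C)C(C)(C)C)[C@@H](C)/C(C)=C/[C@@H](C)/C=C(\C)[C@@H](C)O[Si](C)(C)C(C)(C)C)N1[C@@H](Cc2ccccc2)COC1=O | intermediate
23 | (2S,3S,4E,6R,7E,9R)-2,9-bis(tert-butyldimethylsilyloxy)-3,4,6,8-tetramethyldeca-4,7-dien-1-ol | OC[C@@H](O[Si](C)(C)C(C)(C)C)[C@@H](C)/C(C)=C/[C@@H](C)/C=C(\C)[C@@H](C)O[Si](C)(C)C(C)(C)C | intermediate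
24 | (2S,3S,4E,6R,7E,9R)-2,9-bis(tert-butyldimethylsilyloxy)-3,4,6,8-tetramethyldeca-4,7-dienal | O=C[C@@H](O[Si](C)(C)C(C)(C)C)[C@@H](C)/C(C)=C/[C@@H](C)/C=C(\C)[C@@H](C)O[Si](C)(C)C(C)(C)C | intermediate
25 | ethyl 2-methyl-3-oxobutanoate (ethyl 2-methylacetoacetate) | CCOC(=O)C(C)C(C)=O | starting material
26 | sodium lithium dianion of 25 (deprotonated at C2 and C4) | [Na+].[Li+].[CH2-]C(=O)[C-](C)C(=O)OCC | intermediate
27 | ethyl (6S,7S,8E,10R,11E,13R)-6,13-bis(tert-butyldimethylsilyloxy)-5-hydroxy-2,7,8,10,12-pentamethyl-3-oxotetradeca-8,11-dienoate (C2/C5 epimer mixture) | CCOC(=O)C(C)C(=O)CC(O)[C@@H](O[Si](C)(C)C(C)(C)C)[C@@H](C)/C(C)=C/[C@@H](C)/C=C(\C)[C@@H](C)O[Si](C)(C)C(C)(C)C | intermediate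
28 | ethyl (6S,7S,8E,10R,11E,13R)-6,13-bis(tert-butyldimethylsilyloxy)-2,7,8,10,12-pentamethyl-3,5-dioxotetradeca-8,11-dienoate | CCOC(=O)C(C)C(=O)CC(=O)[C@@H](O[Si](C)(C)C(C)(C)C)[C@@H](C)/C(C)=C/[C@@H](C)/C=C(\C)[C@@H](C)O[Si](C)(C)C(C)(C)C | intermediate
29 | 6-[(1S,2S,3E,5R,6E,8R)-1,8-bis(tert-butyldimethylsilyloxy)-2,3,5,7-tetramethylnona-3,6-dien-1-yl]-4-hydroxy-3-methyl-2H-pyran-2-one | Cc1c(O)cc([C@@H](O[Si](C)(C)C(C)(C)C)[C@@H](C)/C(C)=C/[C@@H](C)/C=C(\C)[C@@H](C)O[Si](C)(C)C(C)(C)C)oc1=O | intermediate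
30 | 6-[(1S,2S,3E,5R,6E,8R)-1,8-bis(tert-butyldimethylsilyloxy)-2,3,5,7-tetramethylnona-3,6-dien-1-yl]-4-methoxy-3-methyl-2H-pyran-2-one | COc1cc([C@@H](O[Si](C)(C)C(C)(C)C)[C@@H](C)/C(C)=C/[C@@H](C)/C=C(\C)[C@@H](C)O[Si](C)(C)C(C)(C)C)oc(=O)c1C | intermediate
31 | 6-[(1S,2S,3E,5R,6E,8R)-1,8-dihydroxy-2,3,5,7-tetramethylnona-3,6-dien-1-yl]-4-methoxy-3-methyl-2H-pyran-2-one | COc1cc([C@@H](O)[C@@H](C)/C(C)=C/[C@@H](C)/C=C(\C)[C@@H](C)O)oc(=O)c1C | target

**Totals and risks**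

Total steps: 20. Longest linear sequence: 20 steps (1 → 31); the route is linear, with 2, 9, 14 and 25 entering as bought building blocks.

The three steps most likely to fail:

Step 9 (Johnson–Claisen). At 135 °C with acid, the hindered allylic alcohol 13 may ionise or eliminate before it rearranges. The fallback sets out from 13 and uses an Ireland–Claisen rearrangement under basic, low-temperature conditions. Acetylation (Ac2O, pyridine, DMAP) gives the acetate ester F1. Enolisation with LiN(i-Pr)2 in the presence of Me3SiCl and Et3N in THF at −78 °C gives the O-trimethylsilyl ketene acetal F2. On warming to rt and then 50 °C this rearranges through the same chair transition state to the trimethylsilyl ester F3. Aqueous work-up hydrolyses F3 to acid 17, where the fallback comes back to the route; step 10 is then not needed.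

Step 14 (reductive removal of the auxiliary). With the hindered α-silyloxy, β-branched imide 22, hydride may attack the ring carbonyl and open the oxazolidinone. The fallback sets out from 21, before silylation. Aminolysis with MeNH(OMe)·HCl and AlMe3 in CH2Cl2 gives the hydroxy Weinreb amide F4. Silylation with t-BuMe2SiOTf and 2,6-lutidine gives the silyloxy Weinreb amide F5. Reduction with i-Bu2AlH in THF at −78 °C gives aldehyde 24, where the fallback comes back to the route; steps 13 to 15 are replaced.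

Step 18 (pyranone closure). DBU may epimerise C1', which sits next to the C5 ketone of 28, or the hindered diketo ester may cyclise slowly. The fallback sets out from 24 and closes the ring thermally without base. Vinylogous aldol addition of the lithium dienolate of bought 2,2,5,6-tetramethyl-4H-1,3-dioxin-4-one (LiN(i-Pr)2, THF, −78 °C) to 24 gives the hydroxy dioxinone F6. Dess–Martin oxidation gives the keto dioxinone F7. Heating F7 in toluene at 110 °C expels acetone and forms the acylketene F8, which is trapped by the enol of its own ketone to give pyranone 29, where the fallback comes back to the route; steps 16 to 18 are replaced.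

**Further compounds**

F1 | step 9 | (2E,4R,5S,6E,8R)-8-(tert-butyldimethylsilyloxy)-3,5,7-trimethylnona-2,6-dien-4-yl acetate | CC(=O)O[C@@H](/C(C)=C/C)[C@@H](C)/C=C(\C)[C@@H](C)O[Si](C)(C)C(C)(C)C
F2 | step 9 | O-trimethylsilyl ketene acetal of F1 | C=C(O[Si](C)(C)C)O[C@@H](/C(C)=C/C)[C@@H](C)/C=C(\C)[C@@H](C)O[Si](C)(C)C(C)(C)C
F3 | step 9 | trimethylsilyl (3R,4E,6R,7E,9R)-9-(tert-butyldimethylsilyloxy)-3,4,6,8-tetramethyldeca-4,7-dienoate | C[Si](C)(C)OC(=O)C[C@@H](C)/C(C)=C/[C@@H](C)/C=C(\C)[C@@H](C)O[Si](C)(C)C(C)(C)C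
F4 | step 14 | (2S,3S,4E,6R,7E,9R)-9-(tert-butyldimethylsilyloxy)-2-hydroxy-N-methoxy-N,3,4,6,8-pentamethyldeca-4,7-dienamide | CON(C)C(=O)[C@@H](O)[C@@H](C)/C(C)=C/[C@@H](C)/C=C(\C)[C@@H](C)O[Si](C)(C)C(C)(C)C
F5 | step 14 | (2S,3S,4E,6R,7E,9R)-2,9-bis(tert-butyldimethylsilyloxy)-N-methoxy-N,3,4,6,8-pentamethyldeca-4,7-dienamide | CON(C)C(=O)[C@@H](O[Si](C)(C)C(C)(C)C)[C@@H](C)/C(C)=C/[C@@H](C)/C=C(\C)[C@@H](C)O[Si](C)(C)C(C)(C)C
F6 | step 18 | 6-[(3S,4S,5E,7R,8E,10R)-3,10-bis(tert-butyldimethylsilyloxy)-2-hydroxy-4,5,7,9-tetramethylundeca-5,8-dien-1-yl]-2,2,5-trimethyl-4H-1,3-dioxin-4-one (C2 epimer mixture) | CC1=C(CC(O)[C@@H](O[Si](C)(C)C(C)(C)C)[C@@H](C)/C(C)=C/[C@@H](C)/C=C(\C)[C@@H](C)O[Si](C)(C)C(C)(C)C)OC(C)(C)OC1=O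
F7 | step 18 | 6-[(3S,4S,5E,7R,8E,10R)-3,10-bis(tert-butyldimethylsilyloxy)-4,5,7,9-tetramethyl-2-oxoundeca-5,8-dien-1-yl]-2,2,5-trimethyl-4H-1,3-dioxin-4-one | CC1=C(CC(=O)[C@@H](O[Si](C)(C)C(C)(C)C)[C@@H](C)/C(C)=C/[C@@H](C)/C=C(\C)[C@@H](C)O[Si](C)(C)C(C)(C)C)OC(C)(C)OC1=O
F8 | step 18 | acylketene (6S,7S,8E,10R,11E,13R)-6,13-bis(tert-butyldimethylsilyloxy)-2,7,8,10,12-pentamethyltetradeca-1,8,11-triene-1,3,5-trione | O=C=C(C)C(=O)CC(=O)[C@@H](O[Si](C)(C)C(C)(C)C)[C@@H](C)/C(C)=C/[C@@H](C)/C=C(\C)[C@@H](C)O[Si](C)(C)C(C)(C)C
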